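**Retrosynthetic overview**

- Target 18 ⇐ benzyl ether 17 (hydrogenolysis) ⇐ o-hydroxy diaryl ketone 14 (C=O to CH2 through an o-quinone methide).
- 14 ⇐ aryne 13 + 4-(benzyloxy)benzoic acid 12: the aryne inserts into the acyl C–O bond, forming the ring-A C–OH bond and the ring-A C–C(=O) bond together.
- 13 ⇐ silyl triflate 11 ⇐ phenol 4, by carbamate-directed lithiation between the two oxygens, C-silylation, carbamate cleavage and triflation.
- 4 ⇐ 3-bromo-5-methoxyphenol 1 + 3-vinylanisole 2 (B-alkyl Suzuki coupling makes the CH2CH2 link). No ring is formed anywhere: all three benzene rings are bought.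
- Feature: on the central benzene ring (ring A) the adjacent carbons C1(OH)–C2(CH2Ar)–C3(OMe) carry O, C, O. C2, flanked by two oxygens, is the carbanion carbon of a 3-methoxybenzyne after an O-nucleophile has attacked the remote aryne carbon C1.

Key step: step 5

Remark: the target has no stereocentre and is achiral, so the structure given is a single compound and no stereocontrol is needed.

**Step 1**
Reactants: 1 3-bromo-5-methoxyphenol; 2 3-vinylanisole
Product: 4 3-methoxy-5-[2-(3-methoxyphenyl)ethyl]phenol, via alkylborane 3 (not isolated)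
Conditions: 2, 9-BBN-H (1.1 equiv), THF, 0 °C to rt; then 1, PdCl2(dppf) (3 mol%), 3 M aq NaOH (3 equiv), THF, 65 °C; work-up at pH 5
Reagents that add atoms: none
Why: 9-BBN hydroborates the styrene at the terminal carbon and the primary B-alkyl group is then transferred to the aryl bromide in a hydroxide-promoted B-alkyl Suzuki–Miyaura coupling, the extra base holding the phenol as its phenoxide, which is meta to the C–Br bond and should not block oxidative addition.

**Step 2**
Reactants: 4 3-methoxy-5-[2-(3-methoxyphenyl)ethyl]phenol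
Product: 5 3-methoxy-5-[2-(3-methoxyphenyl)ethyl]phenyl N-(propan-2-yl)carbamate
Conditions: i-PrNCO (1.5 equiv), Et3N (0.2 equiv), CH2Cl2, rt
Reagents that add atoms: isopropyl isocyanate, CC(C)N=C=O
Why: Amine-catalysed addition of the phenol O–H across the isocyanate (carbamoylation) installs a strong directed-metalation group that can later be removed under mild base.

**Step 3**
Reactants: 5 3-methoxy-5-[2-(3-methoxyphenyl)ethyl]phenyl N-(propan-2-yl)carbamate
Product: 9 3-methoxy-5-[2-(3-methoxyphenyl)ethyl]-2-(trimethylsilyl)phenyl N-(propan-2-yl)carbamate, via N-silyl carbamate 6 (not isolated), via aryllithium 7 (not isolated), via bis-silyl carbamate 8 (not isolated)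
Conditions: TBSOTf (1.1 equiv), TMEDA, Et2O, 0 °C to rt; n-BuLi (2.0 equiv), TMEDA, −78 °C; TMSCl, −78 °C to rt; aq NaHSO4
Reagents that add atoms: chlorotrimethylsilane, C[Si](C)(C)Cl
Why: Directed ortho-metalation: once in situ N-silylation has masked the N–H, n-BuLi/TMEDA removes the C2 proton flanked by the carbamate oxygen and the OMe group (the cooperative site, far more acidic at −78 °C than any position of the anisole ring), TMSCl traps the aryllithium and the acidic work-up cleaves the N–Si bond.

**Step 4**
Reactants: 9 3-methoxy-5-[2-(3-methoxyphenyl)ethyl]-2-(trimethylsilyl)phenyl N-(propan-2-yl)carbamate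
Product: 11 3-methoxy-5-[2-(3-methoxyphenyl)ethyl]-2-(trimethylsilyl)phenyl trifluoromethanesulfonate, via silylphenol 10 (not isolated)
Conditions: DBU (1.5 equiv), Et2NH (1.2 equiv), MeCN, 40 °C; then PhNTf2 (1.5 equiv), rt
Reagents that add atoms: N-phenylbis(trifluoromethanesulfonimide), O=S(=O)(N(c1ccccc1)S(=O)(=O)C(F)(F)F)C(F)(F)F
Why: DBU deprotonates the carbamate N–H and triggers E1cB loss of isopropyl isocyanate (scavenged by Et2NH as a urea), and the freed phenoxide is triflated in the same flask by PhNTf2, a base-only sequence that avoids protodesilylation of the electron-rich arylsilane.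

**Step 5**
Reactants: 11 3-methoxy-5-[2-(3-methoxyphenyl)ethyl]-2-(trimethylsilyl)phenyl trifluoromethanesulfonate; 12 4-(benzyloxy)benzoic acid
Product: 14 [4-(benzyloxy)phenyl]{2-hydroxy-6-methoxy-4-[2-(3-methoxyphenyl)ethyl]phenyl}methanone, via aryne 13 (not isolated)
Conditions: 11 (1.0 equiv), 12 (1.2 equiv), CsF (4 equiv), THF, 125 °C, sealed tube; dilute HCl work-up
Reagents that add atoms: none
Why: Fluoride attacks silicon and triflate leaves from the neighbouring carbon to give aryne 13; the caesium carboxylate of 12 adds through oxygen to the aryne carbon remote from OMe, the aryl anion formed on the carbon next to OMe attacks the ester carbonyl, and the four-membered alkoxide opens to the o-acyl phenoxide, so the aryne is formally inserted into the acyl C–O bond and the ring-A C–O and C–C(=O) bonds form in one operation. The closest known reaction type is the fluoride-induced C–O insertion of arynes into carboxylic acids in hot THF, which gives o-hydroxyaryl ketones; here it is applied to a more substituted 3-methoxyaryne. No ring is closed and no stereocentre is created. The step needs regioselective addition to the unsymmetrical aryne, which the OMe group should secure by distorting the triple bond towards attack at the remote carbon and by stabilising inductively the negative charge that develops on the adjacent carbon; the alkyl chain, meta to the attacked carbon, has no comparable influence. It also needs the intramolecular acyl shift to outrun protonation of the aryl anion (which would stop at the aryl ester), and the aprotic solvent, the high temperature and the excess CsF that keeps the acid as its carboxylate serve this.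

**Step 6**
Reactants: 14 [4-(benzyloxy)phenyl]{2-hydroxy-6-methoxy-4-[2-(3-methoxyphenyl)ethyl]phenyl}methanone
Product: 17 2-{[4-(benzyloxy)phenyl]methyl}-3-methoxy-5-[2-(3-methoxyphenyl)ethyl]phenol, via aryl ethyl carbonate 15 (not isolated), via o-quinone methide 16 (not isolated)
Conditions: ClCO2Et (1.2 equiv), Et3N (1.3 equiv), THF, 0 °C; filter; NaBH4 (4 equiv), THF–H2O, 0 °C to rt
Reagents that add atoms: none
Why: Carbonate-activated borohydride deoxygenation of an o-hydroxyaryl ketone: hydride reduces the ketone of 15, the ethoxycarbonyl group shifts to the benzylic alkoxide and is expelled to give o-quinone methide 16, and a second hydride adds at the exocyclic carbon to give the o-benzylphenol, leaving the benzyl ether and both methyl ethers untouched.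

**Step 7**
Reactants: 17 2-{[4-(benzyloxy)phenyl]methyl}-3-methoxy-5-[2-(3-methoxyphenyl)ethyl]phenol
Product: 18 2-[(4-hydroxyphenyl)methyl]-3-methoxy-5-[2-(3-methoxyphenyl)ethyl]phenol (IN0509)
Conditions: H2 (1 atm), 10% Pd/C, EtOAc–MeOH, rt
Reagents that add atoms: none
Why: Pd-catalysed hydrogenolysis cleaves the benzylic C–O bond of the benzyl aryl ether to free the phenol, while the diarylmethane and bibenzyl C–C bonds and the aryl methyl ethers are inert under these neutral conditions.

**Compound list**

1 | 3-bromo-5-methoxyphenol | COc1cc(O)cc(Br)c1 | starting material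
2 | 3-vinylanisole (1-ethenyl-3-methoxybenzene) | COc1cccc(C=C)c1 | starting material
3 | 9-[2-(3-methoxyphenyl)ethyl]-9-borabicyclo[3.3.1]nonane | COc1cccc(CCB2C3CCCC2CCC3)c1 | intermediate (not isolated)
4 | 3-methoxy-5-[2-(3-methoxyphenyl)ethyl]phenol | COc1cccc(CCc2cc(O)cc(OC)c2)c1 | intermediate
5 | 3-methoxy-5-[2-(3-methoxyphenyl)ethyl]phenyl N-(propan-2-yl)carbamate | COc1cccc(CCc2cc(OC)cc(OC(=O)NC(C)C)c2)c1 | intermediate
6 | 3-methoxy-5-[2-(3-methoxyphenyl)ethyl]phenyl N-(tert-butyldimethylsilyl)-N-(propan-2-yl)carbamate | COc1cccc(CCc2cc(OC)cc(OC(=O)N(C(C)C)[Si](C)(C)C(C)(C)C)c2)c1 | intermediate (not isolated)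
7 | 2-lithio derivative of 6 (lithium at the carbon between OMe and the carbamate oxygen) | COc1cccc(CCc2cc(OC)c([Li])c(OC(=O)N(C(C)C)[Si](C)(C)C(C)(C)C)c2)c1 | intermediate (not isolated)
8 | 3-methoxy-5-[2-(3-methoxyphenyl)ethyl]-2-(trimethylsilyl)phenyl N-(tert-butyldimethylsilyl)-N-(propan-2-yl)carbamate | COc1cccc(CCc2cc(OC)c([Si](C)(C)C)c(OC(=O)N(C(C)C)[Si](C)(C)C(C)(C)C)c2)c1 | intermediate (not isolated)
9 | 3-methoxy-5-[2-(3-methoxyphenyl)ethyl]-2-(trimethylsilyl)phenyl N-(propan-2-yl)carbamate | COc1cccc(CCc2cc(OC)c([Si](C)(C)C)c(OC(=O)NC(C)C)c2)c1 | intermediate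
10 | 3-methoxy-5-[2-(3-methoxyphenyl)ethyl]-2-(trimethylsilyl)phenol (present as its DBU-H phenoxide) | COc1cccc(CCc2cc(O)c([Si](C)(C)C)c(OC)c2)c1 | intermediate (not isolated)
11 | 3-methoxy-5-[2-(3-methoxyphenyl)ethyl]-2-(trimethylsilyl)phenyl trifluoromethanesulfonate | COc1cccc(CCc2cc(OC)c([Si](C)(C)C)c(OS(=O)(=O)C(F)(F)F)c2)c1 | intermediate
12 | 4-(benzyloxy)benzoic acid | OC(=O)c1ccc(OCc2ccccc2)cc1 | starting material
13 | 1,2-didehydro-3-methoxy-5-[2-(3-methoxyphenyl)ethyl]benzene (aryne) | COC1=CC(CCc2cccc(OC)c2)=CC#C1 | intermediate (not isolated)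
14 | [4-(benzyloxy)phenyl]{2-hydroxy-6-methoxy-4-[2-(3-methoxyphenyl)ethyl]phenyl}methanone | COc1cccc(CCc2cc(O)c(C(=O)c3ccc(OCc4ccccc4)cc3)c(OC)c2)c1 | intermediate
15 | 2-[4-(benzyloxy)benzoyl]-3-methoxy-5-[2-(3-methoxyphenyl)ethyl]phenyl ethyl carbonate | COc1cccc(CCc2cc(OC(=O)OCC)c(C(=O)c3ccc(OCc4ccccc4)cc3)c(OC)c2)c1 | intermediate (not isolated)
16 | 6-{[4-(benzyloxy)phenyl]methylidene}-5-methoxy-3-[2-(3-methoxyphenyl)ethyl]cyclohexa-2,4-dien-1-one (drawn Z; the geometry is of no consequence) | O=C1C=C(CCc2cccc(OC)c2)C=C(OC)/C1=C/c1ccc(OCc2ccccc2)cc1 | intermediate (not isolated)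
17 | 2-{[4-(benzyloxy)phenyl]methyl}-3-methoxy-5-[2-(3-methoxyphenyl)ethyl]phenol | COc1cccc(CCc2cc(O)c(Cc3ccc(OCc4ccccc4)cc3)c(OC)c2)c1 | intermediate
18 | 2-[(4-hydroxyphenyl)methyl]-3-methoxy-5-[2-(3-methoxyphenyl)ethyl]phenol (IN0509) | COc1cccc(CCc2cc(O)c(Cc3ccc(O)cc3)c(OC)c2)c1 | target

**Step count**

Total step count: 7. Longest linear sequence: 7 steps (1 and 2 to 18); acid 12 enters as bought material in step 5.

**Steps most likely to fail**

1. Step 5 (aryne insertion). The aryl anion may be protonated before the acyl group shifts, so that the reaction stops at simple O-arylation. The carboxylate may also add with poor regiocontrol, or the product phenoxide may be arylated by a second aryne. The fallback sets out from phenol 4 and comes back at ketone 14. MOMCl and i-Pr2NEt in CH2Cl2 should give 1-methoxy-3-(methoxymethoxy)-5-[2-(3-methoxyphenyl)ethyl]benzene F1. n-BuLi/TMEDA in THF at 0 °C should lithiate C2 between the two oxygens, and addition of 4-(benzyloxy)benzaldehyde should give the racemic diaryl carbinol [4-(benzyloxy)phenyl]{2-methoxy-6-(methoxymethoxy)-4-[2-(3-methoxyphenyl)ethyl]phenyl}methanol F2. MnO2 (or Dess–Martin periodinane) should oxidise it to the MOM-protected ketone [4-(benzyloxy)phenyl]{2-methoxy-6-(methoxymethoxy)-4-[2-(3-methoxyphenyl)ethyl]phenyl}methanone F3. HCl in MeOH at 40 °C should then remove the MOM group to give 14, and the route continues with step 6.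

2. Step 3 (directed lithiation and silylation). N-silylation may be incomplete, so that butyllithium is consumed at the carbamate. The carbamoyl group of the aryllithium may migrate to carbon (anionic ortho-Fries shift) before the silyl chloride captures it, or metalation may occur away from C2. The fallback sets out from alkylborane 3 (made from 2 as in step 1) and comes back at aryne 13, and so at 14. It avoids the lithiation by building the regioisomeric aryne precursor from a guaiacol.
   - Suzuki coupling of 3 with 4-bromo-2-methoxyphenol (COc1cc(Br)ccc1O) under the step 1 conditions should give 2-methoxy-4-[2-(3-methoxyphenyl)ethyl]phenol F4.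
   - NBS with catalytic i-Pr2NH in CH2Cl2 should brominate the only free position ortho to the phenol and give 2-bromo-6-methoxy-4-[2-(3-methoxyphenyl)ethyl]phenol F5.
   - HMDS in THF at reflux should give the silyl ether {2-bromo-6-methoxy-4-[2-(3-methoxyphenyl)ethyl]phenoxy}trimethylsilane F6.
   - n-BuLi at −78 °C should effect bromine–lithium exchange and a 1,3 O-to-C silyl shift (retro-Brook) to the lithium salt of 2-methoxy-4-[2-(3-methoxyphenyl)ethyl]-6-(trimethylsilyl)phenol F7.
   - Tf2O in the same flask should give 2-methoxy-4-[2-(3-methoxyphenyl)ethyl]-6-(trimethylsilyl)phenyl trifluoromethanesulfonate F8, which under the step 5 conditions loses TMS and triflate from the same two carbons and gives the same aryne 13.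

3. Step 6 (deoxygenation). The aqueous borohydride may cleave the aryl carbonate before the hindered, doubly ortho-substituted ketone is reduced, which would return 14. The sequence may also stall at the benzylic alcohol. The fallback sets out from ketone 14 and comes back at 17. LiAlH4 in THF should reduce the carbonyl group to the racemic benzhydrol 2-{[4-(benzyloxy)phenyl](hydroxy)methyl}-3-methoxy-5-[2-(3-methoxyphenyl)ethyl]phenol F9. Et3SiH with TFA in CH2Cl2 at 0 °C should then remove the doubly benzylic hydroxyl by ionic hydrogenation to give 17, ready for step 7.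

**Further compounds**

F1 | step 5 | 1-methoxy-3-(methoxymethoxy)-5-[2-(3-methoxyphenyl)ethyl]benzene | COCOc1cc(OC)cc(CCc2cccc(OC)c2)c1
F2 | step 5 | [4-(benzyloxy)phenyl]{2-methoxy-6-(methoxymethoxy)-4-[2-(3-methoxyphenyl)ethyl]phenyl}methanol (racemic) | COCOc1cc(CCc2cccc(OC)c2)cc(OC)c1C(O)c1ccc(OCc2ccccc2)cc1
F3 | step 5 | [4-(benzyloxy)phenyl]{2-methoxy-6-(methoxymethoxy)-4-[2-(3-methoxyphenyl)ethyl]phenyl}methanone | COCOc1cc(CCc2cccc(OC)c2)cc(OC)c1C(=O)c1ccc(OCc2ccccc2)cc1
F4 | step 3 | 2-methoxy-4-[2-(3-methoxyphenyl)ethyl]phenol | COc1cccc(CCc2ccc(O)c(OC)c2)c1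
F5 | step 3 | 2-bromo-6-methoxy-4-[2-(3-methoxyphenyl)ethyl]phenol | COc1cccc(CCc2cc(Br)c(O)c(OC)c2)c1
F6 | step 3 | {2-bromo-6-methoxy-4-[2-(3-methoxyphenyl)ethyl]phenoxy}trimethylsilane | COc1cccc(CCc2cc(Br)c(O[Si](C)(C)C)c(OC)c2)c1
F7 | step 3 | 2-methoxy-4-[2-(3-methoxyphenyl)ethyl]-6-(trimethylsilyl)phenol | COc1cccc(CCc2cc([Si](C)(C)C)c(O)c(OC)c2)c1
F8 | step 3 | 2-methoxy-4-[2-(3-methoxyphenyl)ethyl]-6-(trimethylsilyl)phenyl trifluoromethanesulfonate | COc1cccc(CCc2cc([Si](C)(C)C)c(OS(=O)(=O)C(F)(F)F)c(OC)c2)c1
F9 | step 6 | 2-{[4-(benzyloxy)phenyl](hydroxy)methyl}-3-methoxy-5-[2-(3-methoxyphenyl)ethyl]phenol (racemic) | COc1cccc(CCc2cc(O)c(C(O)c3ccc(OCc4ccccc4)cc3)c(OC)c2)c1
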